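**Plan**

1. Retrosynthesis cuts the C2–aryl bond and, in the same operation, the O1–C2 bond of the oxolane (numbering: O1, C2 aryl, C3 CH2OH, C4 veratrylmethyl, C5). C2 is bonded to ring O1 and to C1 of the ring whose para carbon carries the free OH, so C2 is an oxocarbenium carbon in disguise and the arene to be joined is guaiacol itself.
2. The precursor is an open-chain 1,4-diol with a dimethyl acetal at the future C2. It comes from a trans 3-(dimethoxymethyl)-4-veratrylmethyl butyrolactone that is "turned round" by reduction: the lactone carbonyl becomes the C3 CH2OH, the acetal carbon becomes C2, and the easy trans lactone becomes the 3,4-cis oxolane.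
3. The lactone comes from veratraldehyde and dimethyl succinate (Stobbe condensation, asymmetric hydrogenation, ester-selective reduction).
4. Forward order: C4 chain, temporary lactone ring, acetal carbon added, lactone opened, then the oxolane ring is closed and arylated in one flask. No protecting groups are used.
5. Stereochemistry: C4 by Rh catalysis; C3 relayed from C4 (anti alkylation); C2 relayed from C3/C4 (anti attack on the oxocarbenium ion).

Key step: step 6

**Route**

Step 1
Reactants: 1 3,4-dimethoxybenzaldehyde; 2 dimethyl succinate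
Product: 3 (E)-4-(3,4-dimethoxyphenyl)-3-(methoxycarbonyl)but-3-enoic acid
Conditions: NaOMe, MeOH, reflux; then aq. HCl
Reagents that add atoms: none
Why: Stobbe condensation, in which the succinate enolate adds to the aldehyde, the alkoxide lactonises onto the distal ester and E1cB opening of the paraconate should give the conjugated half-ester with the free acid on the CH2 arm, mainly as the E alkene.

Step 2
Reactants: 3 (E)-4-(3,4-dimethoxyphenyl)-3-(methoxycarbonyl)but-3-enoic acid
Product: 4 (R)-4-(3,4-dimethoxyphenyl)-3-(methoxycarbonyl)butanoic acid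
Conditions: H2 (5 bar), [Rh(cod)(Et-DuPhos)]BF4 (0.5 mol %; the ligand enantiomer that gives the R acid, both are sold), NaOMe (0.1 equiv), MeOH, rt
Reagents that add atoms: none
Why: Rh(I)–bisphosphine asymmetric hydrogenation of an itaconate-type half-ester, in which the carboxylate and the alkene chelate rhodium and the C2-symmetric ligand selects one alkene face, should set the R centre that becomes C4.

Step 3
Reactants: 4 (R)-4-(3,4-dimethoxyphenyl)-3-(methoxycarbonyl)butanoic acid
Product: 6 (R)-4-(3,4-dimethoxybenzyl)oxolan-2-one, via hydroxy acid 5 (not isolated)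
Conditions: KOH (1 equiv), EtOH; CaCl2, NaBH4, −10 °C → rt; then 3 M HCl, rt
Reagents that add atoms: none
Why: Chemoselective ester reduction by calcium borohydride, which leaves the potassium carboxylate untouched, followed by acid lactonisation of the γ-hydroxy acid, should give the β-substituted lactone without touching the stereocentre.

Step 4
Reactants: 6 (R)-4-(3,4-dimethoxybenzyl)oxolan-2-one
Product: 8 (3S,4R)-4-(3,4-dimethoxybenzyl)-3-(dimethoxymethyl)oxolan-2-one, via silyl ketene acetal 7 (not isolated)
Conditions: LDA, THF, −78 °C; TMSCl; then HC(OMe)3, TMSOTf (10 mol %), CH2Cl2, −78 °C; NaHCO3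
Reagents that add atoms: trimethyl orthoformate, COC(OC)OC
Why: Mukaiyama-type addition of a silyl ketene acetal to the dimethoxycarbenium ion released from the orthoester (a formyl cation equivalent) should take place on the face anti to the C4 veratrylmethyl group and give the trans lactone, which is also the thermodynamic isomer.

Step 5
Reactants: 8 (3S,4R)-4-(3,4-dimethoxybenzyl)-3-(dimethoxymethyl)oxolan-2-one
Product: 9 (2R,3R)-2-(3,4-dimethoxybenzyl)-3-(dimethoxymethyl)butane-1,4-diol
Conditions: LiAlH4, THF, 0 °C; aq. NaOH work-up
Reagents that add atoms: none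
Why: LiAlH4 reduction of a lactone to the 1,4-diol, in which the dimethyl acetal is inert to hydride and to the basic work-up, should keep the aldehyde carbon masked so that the neighbouring centre cannot epimerise.

Step 6
Reactants: 9 (2R,3R)-2-(3,4-dimethoxybenzyl)-3-(dimethoxymethyl)butane-1,4-diol; 10 guaiacol (2-methoxyphenol)
Product: 12 4'-O-methyllariciresinol {4-[(2S,3R,4R)-4-(3,4-dimethoxybenzyl)-3-(hydroxymethyl)oxolan-2-yl]-2-methoxyphenol}, via cyclic methyl acetal 11 (not isolated)
Conditions: CSA (5 mol %), CH2Cl2, rt; then 10 (5 equiv), BF3·OEt2 (2.5 equiv), −78 → −30 °C; aq. NaHCO3 quench at −30 °C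
Reagents that add atoms: none
Why: CSA-catalysed transacetalisation should close the oxolane by 5-exo attack of the C4 CH2OH oxygen on the methoxycarbenium ion of the acetal (the C3 CH2OH could only give an oxetane), and BF3 should then ionise 11 to the cyclic oxocarbenium ion C2=O1+, which is captured in a Friedel–Crafts step by C4 of guaiacol, para to its OH. The closest known reaction type is the Lewis-acid C-arylation of lactol methyl ethers and furanosyl donors by electron-rich arenes (Friedel–Crafts C-glycosylation). The new C2 centre is set by the substrate: the C3 CH2OH and C4 veratrylmethyl groups are cis and lie on one face, so the arene should attack the envelope (C4 as flap, veratrylmethyl pseudo-equatorial) from the inside on the other face and end trans to C3 (2S). On guaiacol the OH is the stronger donor and its para carbon is the least hindered site for a secondary, α-branched cation; O-aryl acetals that form are re-ionised by BF3 and should drain to the C–C product, and the excess of guaiacol should outrun the internal veratryl ring, which can reach C2 only through a strained benzo-bridged transition state on the hindered face. The reaction must be quenched cold, because the product is a p-hydroxybenzyl ether that acid can re-ionise at C2 (quinone methide), with loss to an aryltetralin or a bis-aryl compound.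

**Compound list**

1 | 3,4-dimethoxybenzaldehyde (veratraldehyde) | COc1ccc(C=O)cc1OC | starting material
2 | dimethyl succinate | COC(=O)CCC(=O)OC | starting material
3 | (E)-4-(3,4-dimethoxyphenyl)-3-(methoxycarbonyl)but-3-enoic acid | OC(=O)C/C(=C\c1ccc(OC)c(OC)c1)C(=O)OC | intermediate
4 | (R)-4-(3,4-dimethoxyphenyl)-3-(methoxycarbonyl)butanoic acid | OC(=O)C[C@@H](Cc1ccc(OC)c(OC)c1)C(=O)OC | intermediate
5 | (R)-3-(3,4-dimethoxybenzyl)-4-hydroxybutanoic acid | OC(=O)C[C@@H](Cc1ccc(OC)c(OC)c1)CO | intermediate (not isolated)
6 | (R)-4-(3,4-dimethoxybenzyl)oxolan-2-one | O=C1C[C@@H](Cc2ccc(OC)c(OC)c2)CO1 | intermediate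
7 | {[(4R)-4-(3,4-dimethoxybenzyl)-4,5-dihydrofuran-2-yl]oxy}trimethylsilane | C[Si](C)(C)OC1=C[C@@H](Cc2ccc(OC)c(OC)c2)CO1 | intermediate (not isolated)
8 | (3S,4R)-4-(3,4-dimethoxybenzyl)-3-(dimethoxymethyl)oxolan-2-one (trans) | O=C1[C@H](C(OC)OC)[C@@H](Cc2ccc(OC)c(OC)c2)CO1 | intermediate
9 | (2R,3R)-2-(3,4-dimethoxybenzyl)-3-(dimethoxymethyl)butane-1,4-diol | OC[C@H](C(OC)OC)[C@@H](Cc1ccc(OC)c(OC)c1)CO | intermediate
10 | guaiacol (2-methoxyphenol) | COc1ccccc1O | starting material
11 | [(3R,4R)-4-(3,4-dimethoxybenzyl)-2-methoxyoxolan-3-yl]methanol (both C2 epimers) | COC1OC[C@H](Cc2ccc(OC)c(OC)c2)[C@@H]1CO | intermediate (not isolated)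
12 | 4'-O-methyllariciresinol, 4-[(2S,3R,4R)-4-(3,4-dimethoxybenzyl)-3-(hydroxymethyl)oxolan-2-yl]-2-methoxyphenol | COc1cc([C@H]2OC[C@H](Cc3ccc(OC)c(OC)c3)[C@@H]2CO)ccc1O | target

**Count**

Total steps: 6. Longest linear sequence: 6 steps (1 → 3 → 4 → 6 → 8 → 9 → 12).

**Steps most likely to fail**

Step 6. The arene may be attacked at the wrong ring carbon: ortho to OH by rearrangement of the reversibly formed O-aryl acetal, or para to OMe. The product may also be re-ionised at C2 by the acid, or the oxocarbenium ion may lose its C3 proton and scramble C3. The fallback fixes the ring position with a carbon–metal bond and closes the ring afterwards. It sets out from 9. Hydrolysis (1 M HCl, THF, rt) gives the lactol (3R,4R)-4-(3,4-dimethoxybenzyl)-3-(hydroxymethyl)oxolan-2-ol F1. An excess of [4-(benzyloxy)-3-methoxyphenyl]magnesium bromide F2, made from bought 1-(benzyloxy)-4-bromo-2-methoxybenzene and Mg in THF, adds to the open aldehyde form to give the triol (2R,3R)-2-(3,4-dimethoxybenzyl)-3-{[4-(benzyloxy)-3-methoxyphenyl](hydroxy)methyl}butane-1,4-diol F3 as a mixture of carbinol epimers. CSA (cat.) in CH2Cl2 at 0 °C should close the oxolane by SN1 attack of the C4 CH2OH oxygen on the p-alkoxybenzyl cation, anti to the C3 substituent, to give the benzyl ether {(2S,3R,4R)-2-[4-(benzyloxy)-3-methoxyphenyl]-4-(3,4-dimethoxybenzyl)oxolan-3-yl}methanol F4. Hydrogenolysis (H2, 1 atm, Pd/C, EtOAc, stopped after one equivalent) comes back to the route at 12.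

Step 4. Methanol may be eliminated from the β,β-dimethoxy lactone to give the conjugated enol ether, the enolate may be silylated on carbon, or the trans selectivity may erode. The fallback uses a base-mediated condensation under thermodynamic control. It sets out from 6. Claisen formylation (NaH, HCO2Et, THF, 0 °C → rt) gives (4R)-4-(3,4-dimethoxybenzyl)-3-(hydroxymethylidene)oxolan-2-one F5. Acetalisation (HC(OMe)3, MeOH, TsOH cat., rt) should give the dimethyl acetal with the α-centre equilibrated to trans, and comes back to the route at 8.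

Step 2. Enantiofacial discrimination may be insufficient, or turnover slow, with the electron-rich trisubstituted alkene. The fallback replaces catalysis by classical resolution. It sets out from 3. Hydrogenation over Pd/C (H2, MeOH) gives racemic 4-(3,4-dimethoxyphenyl)-3-(methoxycarbonyl)butanoic acid F6. Crystallisation with 1-phenylethylamine (whichever enantiomer pairs with the R acid in the less soluble salt) should give the 1-phenylethylammonium salt of the R acid F7. Acidification with aq. HCl comes back to the route at 4.

**Further compounds**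

F1 | step 6 | (3R,4R)-4-(3,4-dimethoxybenzyl)-3-(hydroxymethyl)oxolan-2-ol | OC1OC[C@H](Cc2ccc(OC)c(OC)c2)[C@@H]1CO
F2 | step 6 | [4-(benzyloxy)-3-methoxyphenyl]magnesium bromide | COc1cc([Mg]Br)ccc1OCc1ccccc1
F3 | step 6 | (2R,3R)-2-(3,4-dimethoxybenzyl)-3-{[4-(benzyloxy)-3-methoxyphenyl](hydroxy)methyl}butane-1,4-diol | OC[C@H](C(O)c1ccc(OCc2ccccc2)c(OC)c1)[C@@H](Cc1ccc(OC)c(OC)c1)CO
F4 | step 6 | {(2S,3R,4R)-2-[4-(benzyloxy)-3-methoxyphenyl]-4-(3,4-dimethoxybenzyl)oxolan-3-yl}methanol | COc1cc([C@H]2OC[C@H](Cc3ccc(OC)c(OC)c3)[C@@H]2CO)ccc1OCc1ccccc1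
F5 | step 4 | (4R)-4-(3,4-dimethoxybenzyl)-3-(hydroxymethylidene)oxolan-2-one | O=C1OC[C@H](Cc2ccc(OC)c(OC)c2)C1=CO
F6 | step 2 | racemic 4-(3,4-dimethoxyphenyl)-3-(methoxycarbonyl)butanoic acid | OC(=O)CC(Cc1ccc(OC)c(OC)c1)C(=O)OC
F7 | step 2 | 1-phenylethylammonium (R)-4-(3,4-dimethoxyphenyl)-3-(methoxycarbonyl)butanoate (configuration of the amine not encoded in the SMILES) | [O-]C(=O)C[C@@H](Cc1ccc(OC)c(OC)c1)C(=O)OC.CC([NH3+])c1ccccc1
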